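**Plan** (target numbering: O1, C2 = OCH2, C3 = tertiary carbinol bearing the benzyl group, C4 = CH–CH2OH, C5 = CH–aryl)
1. Retrosynthesis cuts, in order: the two aryl O–benzyl bonds and the C3 O–silyl bond; the ring bond C3–C4; the ether bond O1–C2; the vinyl–carbinol C–C bond at C5.
2. Enabling feature: C4 bears CH2OH, so C4 is the radical of a reductively opened terminal oxirane; C3 is an oxygenated carbon flanked by ArCH2, so C3=CHAr is the enol silane of a benzyl ketone. With O1 between them, C4–C5–O1–C2–C3=CHAr is a 3-oxahex-5-enyl radical ending in a styrene.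
3. Forward order: aryl vinyl carbinol, Sharpless kinetic resolution to the epoxy alcohol, O–H insertion of an arylacetyl diazoketone, enol silylation, then the only ring closure (oxolane, radical 5-exo-trig), desilylation, hydrogenolysis.
4. Stereochemistry: C5 comes from the kinetic resolution; C4 and C3 both arise in the ring closure by relay from C5; the oxirane stereocentre is erased on purpose.

Key step: step 6

Remark: 4-(benzyloxy)-3-methoxybenzaldehyde and [4-(benzyloxy)-3-methoxyphenyl]acetic acid are taken as purchasable (each is one benzylation away from vanillin or homovanillic acid).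

**Step 1**
Reactants: 1 4-(benzyloxy)-3-methoxybenzaldehyde
Product: 2 rac-1-[4-(benzyloxy)-3-methoxyphenyl]prop-2-en-1-ol
Conditions: CH2=CHMgBr (1.2 equiv), THF, −78 → 0 °C; then H2O
Reagents that add atoms: vinylmagnesium bromide, C=C[Mg]Br
Why: Grignard 1,2-addition to the aryl aldehyde should give the racemic aryl vinyl carbinol, whose stereocentre is resolved in step 2.

**Step 2**
Reactants: 2 rac-1-[4-(benzyloxy)-3-methoxyphenyl]prop-2-en-1-ol
Product: 3 (S)-[4-(benzyloxy)-3-methoxyphenyl][(2R)-oxiran-2-yl]methanol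
Conditions: Ti(OiPr)4 (15 mol %), L-(+)-diisopropyl tartrate (18 mol %), t-BuOOH (0.45 equiv), 4 Å sieves, CH2Cl2, −20 °C
Reagents that add atoms: tert-butyl hydroperoxide, CC(C)(C)OO
Why: Sharpless kinetic resolution: with the L-(+)-tartrate the (R)-carbinol should be epoxidized much faster than its antipode and with erythro selectivity, so stopping below half conversion should give 3, whose carbinol carbon (descriptor S only because the oxiranyl group now outranks aryl) becomes C5 of the target, while the oxirane CH is erased later.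

**Step 3**
Reactants: 4 [4-(benzyloxy)-3-methoxyphenyl]acetic acid
Product: 6 1-[4-(benzyloxy)-3-methoxyphenyl]-3-diazopropan-2-one, via acid chloride 5 (not isolated)
Conditions: (COCl)2, DMF (cat.), CH2Cl2, 0 °C → rt, evaporate; Me3SiCHN2 (2 equiv), THF/MeCN, 0 °C
Reagents that add atoms: oxalyl chloride, O=C(Cl)C(Cl)=O (chlorine of 5); trimethylsilyldiazomethane, C[Si](C)(C)C=[N+]=[N-] (CHN2 of 6)
Why: Acid chloride formation and C-acylation of trimethylsilyldiazomethane with loss of the silyl group (Arndt–Eistert-type diazoketone synthesis) should give 6; no stereocentre is involved.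

**Step 4**
Reactants: 3 (S)-[4-(benzyloxy)-3-methoxyphenyl][(2R)-oxiran-2-yl]methanol; 6 1-[4-(benzyloxy)-3-methoxyphenyl]-3-diazopropan-2-one
Product: 7 1-[4-(benzyloxy)-3-methoxyphenyl]-3-{(S)-[4-(benzyloxy)-3-methoxyphenyl][(2R)-oxiran-2-yl]methoxy}propan-2-one
Conditions: Rh2(OAc)4 (1 mol %), CH2Cl2, rt, slow addition of 6 (1.5 equiv)
Reagents that add atoms: none
Why: Rh2(OAc)4-catalysed carbenoid O–H insertion into the secondary alcohol should form the α-alkoxy ketone under neutral conditions, so neither a Payne rearrangement of the epoxy alcohol nor ionization of the benzylic carbinol can occur and the carbinol configuration is kept.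

**Step 5**
Reactants: 7 1-[4-(benzyloxy)-3-methoxyphenyl]-3-{(S)-[4-(benzyloxy)-3-methoxyphenyl][(2R)-oxiran-2-yl]methoxy}propan-2-one
Product: 8 tert-butyl{[(1Z)-1-[4-(benzyloxy)-3-methoxyphenyl]-3-{(S)-[4-(benzyloxy)-3-methoxyphenyl][(2R)-oxiran-2-yl]methoxy}prop-1-en-2-yl]oxy}dimethylsilane
Conditions: KN(SiMe3)2, THF, −78 °C; t-BuMe2SiCl, −78 → 0 °C
Reagents that add atoms: tert-butyldimethylsilyl chloride, CC(C)(C)[Si](C)(C)Cl
Why: Kinetic enolization should remove the more acidic benzylic α-proton (aryl-conjugated enolate) and O-silylation should give the (Z)-enol silane, the oxirane being inert to the hindered amide at −78 °C and no stereocentre being touched.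

**Step 6**
Reactants: 8 tert-butyl{[(1Z)-1-[4-(benzyloxy)-3-methoxyphenyl]-3-{(S)-[4-(benzyloxy)-3-methoxyphenyl][(2R)-oxiran-2-yl]methoxy}prop-1-en-2-yl]oxy}dimethylsilane
Product: 9 {(2R,3S,4R)-2-[4-(benzyloxy)-3-methoxyphenyl]-4-{[4-(benzyloxy)-3-methoxyphenyl]methyl}-4-[(tert-butyldimethylsilyl)oxy]oxolan-3-yl}methanol
Conditions: Cp2TiCl (2.2 equiv, from Cp2TiCl2 and Zn dust in THF) added over 2 h to 8 and 1,4-cyclohexadiene (4 equiv), THF, rt; then H2O
Reagents that add atoms: none
Why: Proposed new method: Cp2TiCl should open the terminal oxirane by single-electron transfer to the secondary β-titanoxy radical at C4 (either oxirane epimer gives the same radical), which closes 5-exo-trig onto the silyloxy-bearing alkene carbon C3 because only this mode gives a five-membered ring and a benzylic radical; that radical then takes a hydrogen atom from 1,4-cyclohexadiene. The closest known reaction type is the Nugent–RajanBabu titanocene epoxide–olefin radical cyclization, shown on 3-oxahex-5-enyl radicals ending in a styrene (cinnamyl ethers) but not on an enol silane attacked at its oxygen-bearing carbon. The oxolane should close through a chair-like Beckwith–Houk transition state with the C5 aryl group pseudo-equatorial. C4 is thereby set trans to the aryl group (1,2-induction from C5), and C3 is set with the benzylic carbon cis to the CH2O–titanium arm and trans to the aryl group, which leaves the silyloxy group anti to CH2OH as in the target. The step needs ring closure to outrun reduction of the first radical by a second Cp2TiCl (which would end in deoxygenation), secured by slow addition of the reductant and by the fast closure of an oxygen-containing chain onto an aryl-terminated alkene; it also needs hydrogen-atom transfer to outrun titanium capture of the benzylic radical (which would expel the β-silyloxy group), secured by the weak benzyl–titanium bond, the low Cp2TiCl concentration and the excess diene.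

**Step 7**
Reactants: 9 {(2R,3S,4R)-2-[4-(benzyloxy)-3-methoxyphenyl]-4-{[4-(benzyloxy)-3-methoxyphenyl]methyl}-4-[(tert-butyldimethylsilyl)oxy]oxolan-3-yl}methanol
Product: 10 (3R,4S,5R)-5-[4-(benzyloxy)-3-methoxyphenyl]-3-{[4-(benzyloxy)-3-methoxyphenyl]methyl}-4-(hydroxymethyl)oxolan-3-ol
Conditions: Bu4NF, THF, 0 → 40 °C; then H2O
Reagents that add atoms: none
Why: Fluoride desilylation of the tertiary silyl ether, helped by 1,3-migration of silicon to the neighbouring primary alkoxide, should give the diol while the phenols are still protected and no stereocentre is touched.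

**Step 8**
Reactants: 10 (3R,4S,5R)-5-[4-(benzyloxy)-3-methoxyphenyl]-3-{[4-(benzyloxy)-3-methoxyphenyl]methyl}-4-(hydroxymethyl)oxolan-3-ol
Product: 11 (3R,4S,5R)-5-(4-hydroxy-3-methoxyphenyl)-3-[(4-hydroxy-3-methoxyphenyl)methyl]-4-(hydroxymethyl)oxolan-3-ol
Conditions: H2 (1 atm), 10% Pd on carbon, EtOAc/EtOH, rt
Reagents that add atoms: none
Why: Hydrogenolysis of the two aryl benzyl ethers under neutral conditions should give the target, the benzylic C5–O1 bond of the oxolane being cleaved far more slowly and all stereocentres being kept.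

**Compound list**
1 | 4-(benzyloxy)-3-methoxybenzaldehyde | COc1cc(C=O)ccc1OCc1ccccc1 | starting material
2 | rac-1-[4-(benzyloxy)-3-methoxyphenyl]prop-2-en-1-ol | COc1cc(C(O)C=C)ccc1OCc1ccccc1 | intermediate
3 | (S)-[4-(benzyloxy)-3-methoxyphenyl][(2R)-oxiran-2-yl]methanol | COc1cc([C@H](O)[C@H]2CO2)ccc1OCc1ccccc1 | intermediate
4 | [4-(benzyloxy)-3-methoxyphenyl]acetic acid | COc1cc(CC(=O)O)ccc1OCc1ccccc1 | starting material
5 | [4-(benzyloxy)-3-methoxyphenyl]acetyl chloride | COc1cc(CC(=O)Cl)ccc1OCc1ccccc1 | intermediate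
6 | 1-[4-(benzyloxy)-3-methoxyphenyl]-3-diazopropan-2-one | COc1cc(CC(=O)C=[N+]=[N-])ccc1OCc1ccccc1 | intermediate
7 | 1-[4-(benzyloxy)-3-methoxyphenyl]-3-{(S)-[4-(benzyloxy)-3-methoxyphenyl][(2R)-oxiran-2-yl]methoxy}propan-2-one | COc1cc(CC(=O)CO[C@@H](c2ccc(OCc3ccccc3)c(OC)c2)[C@H]4CO4)ccc1OCc1ccccc1 | intermediate
8 | tert-butyl{[(1Z)-1-[4-(benzyloxy)-3-methoxyphenyl]-3-{(S)-[4-(benzyloxy)-3-methoxyphenyl][(2R)-oxiran-2-yl]methoxy}prop-1-en-2-yl]oxy}dimethylsilane | COc1cc(/C=C(\O[Si](C)(C)C(C)(C)C)CO[C@@H](c2ccc(OCc3ccccc3)c(OC)c2)[C@H]4CO4)ccc1OCc1ccccc1 | intermediate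
9 | {(2R,3S,4R)-2-[4-(benzyloxy)-3-methoxyphenyl]-4-{[4-(benzyloxy)-3-methoxyphenyl]methyl}-4-[(tert-butyldimethylsilyl)oxy]oxolan-3-yl}methanol | COc1cc(C[C@]2(O[Si](C)(C)C(C)(C)C)CO[C@@H](c3ccc(OCc4ccccc4)c(OC)c3)[C@@H]2CO)ccc1OCc1ccccc1 | intermediate
10 | (3R,4S,5R)-5-[4-(benzyloxy)-3-methoxyphenyl]-3-{[4-(benzyloxy)-3-methoxyphenyl]methyl}-4-(hydroxymethyl)oxolan-3-ol | COc1cc(C[C@]2(O)CO[C@@H](c3ccc(OCc4ccccc4)c(OC)c3)[C@@H]2CO)ccc1OCc1ccccc1 | intermediate
11 | (3R,4S,5R)-5-(4-hydroxy-3-methoxyphenyl)-3-[(4-hydroxy-3-methoxyphenyl)methyl]-4-(hydroxymethyl)oxolan-3-ol | COc1cc(C[C@]2(O)CO[C@@H](c3ccc(O)c(OC)c3)[C@@H]2CO)ccc1O | target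

Total step count: 8. Longest linear sequence: 7 (steps 1, 2, 4, 5, 6, 7, 8).

**Steps most likely to fail**

Step 6 (proposed new method). What may go wrong: the C4 radical is reduced by Cp2TiCl before it closes; the benzylic radical is captured by titanium and loses the silyloxy group to give a styrene; or the alkene face at C3 is poorly discriminated. The fallback uses known chemistry, sets out from 3 and comes back at 11. Sonogashira coupling of 1-(benzyloxy)-4-iodo-2-methoxybenzene with prop-2-yn-1-ol (Pd(PPh3)2Cl2, CuI, Et3N) gives 3-[4-(benzyloxy)-3-methoxyphenyl]prop-2-yn-1-ol F1, and CBr4/PPh3 converts it into the propargylic bromide F2. Alkylation of 3 with the propargylic bromide F2 under Ag2O (no base, so no Payne shift) gives the epoxy propargyl ether F3. The precedented Cp2TiCl epoxide–alkyne 5-exo-dig radical cyclization then gives the 4-benzylidene oxolane F4 (C4 again trans to the aryl group; the alkene geometry is irrelevant). NaH/BnBr gives the benzyl ether F5. Dimethyldioxirane in acetone at −20 °C should epoxidize the exocyclic styrene from the face opposite the adjacent CH2OBn group to give the spiro-epoxide F6. H2 over 10% Pd on carbon then cleaves the benzylic C–O bond of the oxirane and all three benzyl ethers to give 11.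

Step 4. What may go wrong: the rhodium carbenoid is diverted into its own electron-rich arene (intramolecular aromatic substitution) or onto the oxirane oxygen instead of the hindered alcohol. The fallback sets out from 3 and comes back at 7. Ag2O-mediated O-alkylation of 3 with 2-bromo-N-methoxy-N-methylacetamide gives the Weinreb amide ether F7. Addition of 4-(benzyloxy)-3-methoxybenzylmagnesium chloride (from the benzyl chloride and Mg) in THF at −78 °C, where the oxirane is not opened, then gives 7.

Step 2. What may go wrong: the two enantiomers are not discriminated well enough at low conversion, and the product oxirane is opened under the titanium conditions. The fallback sets out from 2 and comes back at 7. The resolution is run with D-(−)-diisopropyl tartrate past half conversion so that the slow-reacting enantiomer (1R)-1-[4-(benzyloxy)-3-methoxyphenyl]prop-2-en-1-ol F8 is recovered in high enantiomeric purity. Rh2(OAc)4-catalysed O–H insertion of 6 gives the allyl ether ketone F9. Dimethyldioxirane epoxidation of its terminal alkene gives 7 together with its oxirane epimer F10, and both converge on the same radical in step 6.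

**Further compounds**
F1 | step 6 | 3-[4-(benzyloxy)-3-methoxyphenyl]prop-2-yn-1-ol | COc1cc(C#CCO)ccc1OCc1ccccc1
F2 | step 6 | 1-(benzyloxy)-4-(3-bromoprop-1-yn-1-yl)-2-methoxybenzene | COc1cc(C#CCBr)ccc1OCc1ccccc1
F3 | step 6 | (2R)-2-[(S)-[4-(benzyloxy)-3-methoxyphenyl]({3-[4-(benzyloxy)-3-methoxyphenyl]prop-2-yn-1-yl}oxy)methyl]oxirane | COc1cc(C#CCO[C@@H](c2ccc(OCc3ccccc3)c(OC)c2)[C@H]4CO4)ccc1OCc1ccccc1
F4 | step 6 | {(2R,3S)-2-[4-(benzyloxy)-3-methoxyphenyl]-4-{[4-(benzyloxy)-3-methoxyphenyl]methylidene}oxolan-3-yl}methanol (E/Z mixture) | COc1cc(C=C2CO[C@@H](c3ccc(OCc4ccccc4)c(OC)c3)[C@@H]2CO)ccc1OCc1ccccc1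
F5 | step 6 | (2R,3S)-2-[4-(benzyloxy)-3-methoxyphenyl]-4-{[4-(benzyloxy)-3-methoxyphenyl]methylidene}-3-[(benzyloxy)methyl]oxolane (E/Z mixture) | COc1cc(C=C2CO[C@@H](c3ccc(OCc4ccccc4)c(OC)c3)[C@@H]2COCc5ccccc5)ccc1OCc1ccccc1
F6 | step 6 | (3R,6R,7S)-2,6-bis[4-(benzyloxy)-3-methoxyphenyl]-7-[(benzyloxy)methyl]-1,5-dioxaspiro[2.4]heptane (epimers at C2) | COc1cc(C3O[C@]34CO[C@@H](c5ccc(OCc6ccccc6)c(OC)c5)[C@@H]4COCc7ccccc7)ccc1OCc1ccccc1
F7 | step 4 | 2-{(S)-[4-(benzyloxy)-3-methoxyphenyl][(2R)-oxiran-2-yl]methoxy}-N-methoxy-N-methylacetamide | CON(C)C(=O)CO[C@@H](c1ccc(OCc2ccccc2)c(OC)c1)[C@H]3CO3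
F8 | step 2 | (1R)-1-[4-(benzyloxy)-3-methoxyphenyl]prop-2-en-1-ol | COc1cc([C@H](O)C=C)ccc1OCc1ccccc1
F9 | step 2 | 1-[4-(benzyloxy)-3-methoxyphenyl]-3-{[(1R)-1-[4-(benzyloxy)-3-methoxyphenyl]prop-2-en-1-yl]oxy}propan-2-one | COc1cc(CC(=O)CO[C@@H](c2ccc(OCc3ccccc3)c(OC)c2)C=C)ccc1OCc1ccccc1
F10 | step 2 | 1-[4-(benzyloxy)-3-methoxyphenyl]-3-{(S)-[4-(benzyloxy)-3-methoxyphenyl][(2S)-oxiran-2-yl]methoxy}propan-2-one | COc1cc(CC(=O)CO[C@@H](c2ccc(OCc3ccccc3)c(OC)c2)[C@@H]4CO4)ccc1OCc1ccccc1
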